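**Retrosynthetic overview**
1. Target 35 ← hydrolysis of the C4 methyl enol ether and aryl silyl ethers ← bridgehead C1 prenylation ← C3 aroylation of bicyclic vinylogous ester 27.
2. Ring B of 27 (C9–C1–C8–C7–C6–C5) ← oxidative 1,2-shift of C8 from C9 to C1 in tricyclic hydroxy enone 25, i.e. ring expansion of a cyclopentane C5–C6–C7–C8–C9.
3. Ring A (C9–C1–C2–C3–C4–C5) ← key step: enolate of hydroazulenone 20 + diketene, C5–C4 acylation then C1–C9 aldol. Enabling feature: C9 is a ketone carbon bonded to both bridgeheads, its neighbour C8 is quaternary so only C5 can enolise, and C1–C2–C3–C4 is the four-carbon 1,3-dioxygenated unit of diketene, whose terminal carbon C1 lies six-ring distance from C9.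
4. Seven-membered ring of 20 ← aldol condensation (C5–C10) ← trans conjugate addition (C6–C14) of the (R)-carvone-derived C10–C14 chain 8 to cyclopentenone 14.
5. Order of ring formation: cyclopentane (from 2-methylcyclopentenone) → cycloheptane → ring A (key step) → ring B (ring expansion).

Key step: step 14

Remark: the target is treated as the enolised β-triketone (C4 enol tautomer as drawn); locants used throughout are C1 (prenylated bridgehead), C2 (ketone), C3 (aroyl-bearing), C4 (enol carbon), C5 (bridgehead), C6, C7 (prenyl-bearing CH), C8 (CMe2), C9 (bridging ketone), and C5–C10H2–C11Me2–C12H(isopropenyl)–C13H2–C14H2–C6 for the seven-membered ring.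

**Step 1**
Reactants: 1 (R)-(−)-carvone
Product: 3 (5S)-2,6,6-trimethyl-5-(prop-1-en-2-yl)cyclohex-2-en-1-one (6,6-dimethylcarvone), via 6-methylcarvone 2 (not isolated)
Conditions: LiN(i-Pr)2, THF, −78 °C; MeI, −78 → 0 °C; then LiN(i-Pr)2, −78 °C; MeI, DMPU, −78 °C → rt
Reagents that add atoms: iodomethane, CI
Why: Kinetic deprotonation of the cross-conjugated enone at the α′ carbon and enolate methylation, run twice, builds the future C11 gem-dimethyl carbon; the adjacent carvone stereocentre (future C12) is not enolisable and is retained.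

**Step 2**
Reactants: 3 6,6-dimethylcarvone
Product: 4 2,3-epoxide of 3 (epoxide expected anti to the isopropenyl group)
Conditions: 30% aq. H2O2, NaOH (0.2 equiv), MeOH, 0 °C → rt
Reagents that add atoms: hydrogen peroxide, OO
Why: Weitz–Scheffer nucleophilic epoxidation attacks only the electron-poor enone alkene and spares the isopropenyl group; the epoxide stereocentres are destroyed in step 3.

**Step 3**
Reactants: 4 epoxy ketone
Product: 5 (3S)-2,2-dimethyl-5-oxo-3-(prop-1-en-2-yl)pentanoic acid
Conditions: H5IO6 (2.5 equiv), THF/H2O, 0 °C → rt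
Reagents that add atoms: water, O
Why: Periodic acid opens the epoxide to the α-keto glycol and cleaves both the glycol bond and the resulting 1,2-dicarbonyl bond (Malaprade-type cleavage), excising the methyl-bearing ring carbon as acetic acid and leaving C10 as acid and C14 as aldehyde with the C12 stereocentre untouched.

**Step 4**
Reactants: 5 acid aldehyde
Product: 6 (3S)-2,2-dimethyl-3-(prop-1-en-2-yl)pentane-1,5-diol
Conditions: LiAlH4, THF, 0 °C → reflux; aq. NaOH work-up
Reagents that add atoms: none
Why: Hydride reduction of acid and aldehyde to the diol; the isolated alkene and the stereocentre are inert.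

**Step 5**
Reactants: 6 diol
Product: 7 (3S)-5-bromo-2,2-dimethyl-3-(prop-1-en-2-yl)pentan-1-ol
Conditions: CBr4 (1.05 equiv), PPh3 (1.1 equiv), CH2Cl2, −20 → 0 °C
Reagents that add atoms: carbon tetrabromide, BrC(Br)(Br)Br
Why: Appel bromination; SN2 displacement of the alkoxyphosphonium ion is possible only at the unhindered C14 carbinol, the neopentyl C10–OH being inert to substitution.

**Step 6**
Reactants: 7 bromo alcohol
Product: 8 [(3S)-5-bromo-2,2-dimethyl-3-(prop-1-en-2-yl)pentyl]oxy(triethyl)silane
Conditions: Et3SiCl, imidazole, CH2Cl2, 0 °C → rt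
Reagents that add atoms: chlorotriethylsilane, CC[Si](Cl)(CC)CC
Why: Silylation masks the neopentyl alcohol so that the bromide can be turned into a Grignard reagent.

**Step 7**
Reactants: 9 2-methylcyclopent-2-en-1-one
Product: 11 (3S)-2,2-dimethyl-3-(3-methylbut-3-en-1-yl)cyclopentan-1-one, via magnesium enolate 10 (not isolated)
Conditions: (3-methylbut-3-en-1-yl)magnesium bromide, CuBr·SMe2 (5 mol %), 1-[2-(diphenylphosphino)ferrocenyl]ethyldicyclohexylphosphine (Josiphos-type, 6 mol %, the enantiomer that delivers the 3S adduct), t-BuOMe, −75 °C; then MeI, DMPU, −75 → 0 °C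
Reagents that add atoms: (3-methylbut-3-en-1-yl)magnesium bromide, C=C(C)CC[Mg]Br; iodomethane, CI
Why: Copper-catalysed asymmetric conjugate addition sets C7 under ligand control, and C-methylation of enolate 10 makes the achiral C8 gem-dimethyl carbon (conjugate addition with enolate trapping).

**Step 8**
Reactants: 11 isopentenyl ketone
Product: 12 (3R)-2,2-dimethyl-3-(3-methylbut-2-en-1-yl)cyclopentan-1-one
Conditions: Co(salen)Cl [salen = N,N′-bis(3,5-di-tert-butylsalicylidene)ethane-1,2-diamine dianion] (3 mol %), PhSiH3 (6 mol %), benzene, 23 °C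
Reagents that add atoms: none
Why: Cobalt-hydride hydrogen-atom-transfer isomerisation moves the 1,1-disubstituted alkene by one position to the trisubstituted prenyl alkene and stops there, so C7 keeps its configuration (the descriptor changes only through priorities).

**Step 9**
Reactants: 12 prenyl ketone
Product: 14 (4S)-5,5-dimethyl-4-(3-methylbut-2-en-1-yl)cyclopent-2-en-1-one, via silyl enol ether 13 (not isolated)
Conditions: LiN(i-Pr)2, Me3SiCl, THF, −78 °C; then Pd(OAc)2 (10 mol %), O2 (1 atm), DMSO, rt
Reagents that add atoms: none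
Why: Saegusa–Ito dehydrogenation; enolisation is possible only toward C5 because C8 is quaternary, and dehydrosilylation by divalent palladium gives the C5=C6 enone without touching C7.

**Step 10**
Reactants: 8 bromide; 14 enone
Product: 17 (3S,4R)-4-[(3S)-5-hydroxy-4,4-dimethyl-3-(prop-1-en-2-yl)pentyl]-2,2-dimethyl-3-(3-methylbut-2-en-1-yl)cyclopentan-1-one, via Grignard reagent 15 (not isolated), via silyl enol ether 16 (not isolated)
Conditions: 8, Mg, THF, 45 °C; then CuBr·SMe2 (10 mol %), Me3SiCl, 14, THF, −78 → −30 °C; then 1 M HCl, THF, rt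
Reagents that add atoms: none
Why: Copper-catalysed conjugate addition of Grignard reagent 15 occurs at C6 anti to the C7 prenyl group (trans-3,4-disubstituted cyclopentanone, substrate control), and the acidic work-up cleaves both silyl ethers.

**Step 11**
Reactants: 17 hydroxy ketone
Product: 18 (3S)-5-[(1R,2S)-3,3-dimethyl-2-(3-methylbut-2-en-1-yl)-4-oxocyclopentyl]-2,2-dimethyl-3-(prop-1-en-2-yl)pentanal
Conditions: Dess–Martin periodinane, NaHCO3, CH2Cl2, 0 °C → rt
Reagents that add atoms: none
Why: Mild periodinane oxidation of the neopentyl alcohol to the non-enolisable C10 aldehyde; no stereocentre is α to a carbonyl that could epimerise.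

**Step 12**
Reactants: 18 keto aldehyde
Product: 19 (3S,3aS,6S)-2,2,7,7-tetramethyl-3-(3-methylbut-2-en-1-yl)-6-(prop-1-en-2-yl)-3,3a,4,5,6,7-hexahydroazulen-1(2H)-one (C5=C10 enone)
Conditions: KOH, MeOH, 60 °C, 0.01 M
Reagents that add atoms: none
Why: Intramolecular aldol condensation closes the seven-membered ring (C5–C10); only C5 can enolise and the aldehyde has no α-hydrogen, so a single ring closure is possible and no stereocentre is created.

**Step 13**
Reactants: 19 bicyclic enone
Product: 20 (3S,3aS,6S)-2,2,7,7-tetramethyl-3-(3-methylbut-2-en-1-yl)-6-(prop-1-en-2-yl)octahydroazulen-1(2H)-one (C5 epimers)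
Conditions: Li, NH3(l), THF, t-BuOH (1.0 equiv), −78 °C; then NH4Cl
Reagents that add atoms: none
Why: Dissolving-metal (Birch-type) conjugate reduction of the hindered enone spares the isolated alkenes; the C5 configuration is immaterial because C5 is enolised in step 14.

**Step 14**
Reactants: 20 hydroazulenone; 21 diketene
Product: 24 tricyclic 9-hydroxy-2,4-dione (ring A cis-fused to the cyclopentane at C5–C9; C9–OH trans to C4), via lithium enolate 22 (not isolated), via acyl enolate 23 (not isolated)
Conditions: LiN(i-Pr)2, THF, −78 → 0 °C; then diketene, −78 → −40 °C; aq. NH4Cl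
Reagents that add atoms: none
Why: LiN(i-Pr)2 removes the only enolisable α-hydrogen of 20 (H-5, C8 being quaternary) to give enolate 22, whose C5 attacks the lactone carbonyl of diketene (C5–C4 bond) and opens the four-membered ring to the terminal enolate 23 (C1=C2–OLi), which adds to the neighbouring C9 ketone and so forms the C1–C9 bond and ring A. The closest known reaction type is the diketene annulation (C-acylation then intramolecular aldol addition) of lithium enolates of α-substituted cyclopentanones. Ring A closes by a 6-(enolexo)-exo-trig aldol addition. C5 is set by attack of diketene on the enolate face anti to the C6–C14 bond of the seven-membered ring (cis to H-6, giving the cis-fused hydroazulenone), and C9 is set by the tether, which lets C1 reach the carbonyl only from the face carrying C4, so the C9–OH ends trans to C4. The step needs C- over O-acylation (lithium enolate of a hindered ketone, low temperature), the facial selectivity at C5 just named (1,2-control by the ring fusion), and aldol closure faster than proton transfer from C3–H2 to the terminal enolate (favoured by the six-membered intramolecular closure at −78 to −40 °C).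

**Step 15**
Reactants: 24 hydroxy diketone
Product: 25 4-methoxy enone (C3=C4–OMe; free C2 ketone; C9–OH)
Conditions: Me3SiCHN2, i-Pr2NEt, MeCN/MeOH, 0 °C → rt
Reagents that add atoms: (trimethylsilyl)diazomethane, C[Si](C)(C)C=[N+]=[N-]
Why: O-methylation of the enolised 1,3-diketone gives the vinylogous ester; the regioisomer with the free C2 ketone is the one carried on (only it can enolise toward C1), and the other isomer is returned to 24 by hydrolysis.

**Step 16**
Reactants: 25 hydroxy vinylogous ester
Product: 27 bicyclo[3.3.1]nonane vinylogous ester (C2 ketone; C4–OMe; C9 ketone; C1–H), via iodane 26 (not isolated)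
Conditions: PhI(OAc)2, KOH, MeOH, −10 → 0 °C
Reagents that add atoms: none
Why: Under Moriarty-type conditions the C2 ketone enolises toward C1 (its only enolisable carbon), C1 is bonded to trivalent iodine (iodane 26), and the C9 alkoxide drives a semipinacol 1,2-shift of C8 from C9 to C1 with loss of iodobenzene. This creates the C9 ketone and ring B; C1 is fixed by the bridged framework (an oxidative ring expansion of this kind is known for diketene-annulation adducts).

**Step 17**
Reactants: 28 3,4-dihydroxybenzoic acid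
Product: 29 tert-butyldimethylsilyl 3,4-bis(tert-butyldimethylsilyloxy)benzoate
Conditions: t-BuMe2SiCl (3.3 equiv), imidazole, DMF, rt
Reagents that add atoms: tert-butyl(chloro)dimethylsilane, CC(C)(C)[Si](C)(C)Cl
Why: Exhaustive silylation protects the catechol and gives a silyl ester that can be converted directly into the acid chloride.

**Step 18**
Reactants: 29 tris-silyl compound
Product: 30 3,4-bis(tert-butyldimethylsilyloxy)benzoyl chloride
Conditions: (COCl)2, DMF (cat.), CH2Cl2, 0 °C → rt
Reagents that add atoms: oxalyl chloride, O=C(Cl)C(=O)Cl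
Why: Vilsmeier-type activation converts the silyl ester into the acid chloride under neutral conditions that leave the aryl silyl ethers intact.

**Step 19**
Reactants: 27 bicyclic vinylogous ester; 30 acid chloride
Product: 32 3-aroyl vinylogous ester (C1–H), via vinyllithium 31 (not isolated)
Conditions: lithium 2,2,6,6-tetramethylpiperidide, THF, −78 °C; then 30, −78 → −20 °C
Reagents that add atoms: none
Why: The vinylic C3–H between the methoxy-bearing C4 and the C2 carbonyl is the kinetically most acidic site, and the vinyllithium is C-acylated by the acid chloride; the aroyl group then also blocks C3 for step 20.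

**Step 20**
Reactants: 32 3-aroyl vinylogous ester
Product: 34 1-prenyl-3-aroyl vinylogous ester, via bridgehead organolithium 33 (not isolated)
Conditions: lithium 2,2,6,6-tetramethylpiperidide, THF, −78 → −40 °C; then prenyl bromide, DMPU, −78 → 0 °C
Reagents that add atoms: 1-bromo-3-methylbut-2-ene, CC(C)=CCBr
Why: Bridgehead deprotonation at C1 (flanked by the C2 and C9 carbonyls, C3 being blocked) gives a pyramidal carbanion that can only be C-alkylated, with retention; the C1 configuration is dictated by the bicyclic cage (bridgehead lithiation–alkylation).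

**Step 21**
Reactants: 34 protected precursor
Product: 35 target CNP0140614.2
Conditions: LiOH·H2O, 1,4-dioxane/H2O (degassed), 90 °C; then 1 M HCl to pH 3
Reagents that add atoms: lithium hydroxide, [Li+].[OH-]
Why: Hydroxide addition–elimination at C4 hydrolyses the doubly activated vinylogous ester and also cleaves both aryl silyl ethers; acidification gives the enolised triketone with all five stereocentres unchanged.

**Compound list**
1 | (R)-(−)-carvone | CC1=CC[C@H](CC1=O)C(C)=C | starting material
2 | 6-methylcarvone, C6 epimers | CC1=CC[C@H](C(C)C1=O)C(C)=C | intermediate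
3 | (5S)-2,6,6-trimethyl-5-(prop-1-en-2-yl)cyclohex-2-en-1-one | CC1=CC[C@H](C(C)(C)C1=O)C(C)=C | intermediate
4 | 2,3-epoxide of 3 (epoxide anti to isopropenyl expected) | CC12OC1C[C@H](C(C)(C)C2=O)C(C)=C | intermediate
5 | (3S)-2,2-dimethyl-5-oxo-3-(prop-1-en-2-yl)pentanoic acid | O=CC[C@H](C(C)(C)C(=O)O)C(C)=C | intermediate
6 | (3S)-2,2-dimethyl-3-(prop-1-en-2-yl)pentane-1,5-diol | OCC[C@H](C(C)(C)CO)C(C)=C | intermediate
7 | (3S)-5-bromo-2,2-dimethyl-3-(prop-1-en-2-yl)pentan-1-ol | BrCC[C@H](C(C)(C)CO)C(C)=C | intermediate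
8 | triethylsilyl ether of 7 | BrCC[C@H](C(C)(C)CO[Si](CC)(CC)CC)C(C)=C | intermediate
9 | 2-methylcyclopent-2-en-1-one | CC1=CCCC1=O | starting material
10 | bromomagnesium enolate of the conjugate adduct | Br[Mg]OC1=C(C)[C@@H](CCC(C)=C)CC1 | intermediate
11 | (3S)-2,2-dimethyl-3-(3-methylbut-3-en-1-yl)cyclopentan-1-one | O=C1CC[C@H](CCC(C)=C)C1(C)C | intermediate
12 | (3R)-2,2-dimethyl-3-(3-methylbut-2-en-1-yl)cyclopentan-1-one | O=C1CC[C@H](CC=C(C)C)C1(C)C | intermediate
13 | trimethylsilyl enol ether of 12 (C5=C9) | C[Si](C)(C)OC1=CC[C@H](CC=C(C)C)C1(C)C | intermediate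
14 | (4S)-5,5-dimethyl-4-(3-methylbut-2-en-1-yl)cyclopent-2-en-1-one | O=C1C=C[C@H](CC=C(C)C)C1(C)C | intermediate
15 | [(3S)-4,4-dimethyl-3-(prop-1-en-2-yl)-5-(triethylsilyloxy)pentyl]magnesium bromide | C=C(C)[C@H](CC[Mg]Br)C(C)(C)CO[Si](CC)(CC)CC | intermediate
16 | trimethylsilyl enol ether of the conjugate adduct, triethylsilyl ether intact | C=C(C)[C@H](CC[C@H]1[C@H](CC=C(C)C)C(C)(C)C(O[Si](C)(C)C)=C1)C(C)(C)CO[Si](CC)(CC)CC | intermediate
17 | (3S,4R)-4-[(3S)-5-hydroxy-4,4-dimethyl-3-(prop-1-en-2-yl)pentyl]-2,2-dimethyl-3-(3-methylbut-2-en-1-yl)cyclopentan-1-one | C=C(C)[C@H](CC[C@H]1[C@H](CC=C(C)C)C(C)(C)C(=O)C1)C(C)(C)CO | intermediate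
18 | (3S)-5-[(1R,2S)-3,3-dimethyl-2-(3-methylbut-2-en-1-yl)-4-oxocyclopentyl]-2,2-dimethyl-3-(prop-1-en-2-yl)pentanal | C=C(C)[C@H](CC[C@H]1[C@H](CC=C(C)C)C(C)(C)C(=O)C1)C(C)(C)C=O | intermediate
19 | (3S,3aS,6S)-2,2,7,7-tetramethyl-3-(3-methylbut-2-en-1-yl)-6-(prop-1-en-2-yl)-3,3a,4,5,6,7-hexahydroazulen-1(2H)-one | C=C(C)[C@@H]1CC[C@H]2[C@H](CC=C(C)C)C(C)(C)C(=O)C2=CC1(C)C | intermediate
20 | (3S,3aS,6S)-2,2,7,7-tetramethyl-3-(3-methylbut-2-en-1-yl)-6-(prop-1-en-2-yl)octahydroazulen-1(2H)-one, C5 epimers | C=C(C)[C@@H]1CC[C@H]2[C@H](CC=C(C)C)C(C)(C)C(=O)C2CC1(C)C | intermediate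
21 | diketene (4-methylideneoxetan-2-one) | C=C1CC(=O)O1 | starting material
22 | lithium enolate of 20 (C5=C9–OLi) | C=C(C)[C@@H]1CC[C@H]2[C@H](CC=C(C)C)C(C)(C)C(O[Li])=C2CC1(C)C | intermediate
23 | C5-acetoacetyl ketone as terminal lithium enolate (C1=C2–OLi), C4 cis to H-6 | C=C(C)[C@@H]1CC[C@H]2[C@H](CC=C(C)C)C(C)(C)C(=O)[C@]2(CC1(C)C)C(=O)CC(=C)O[Li] | intermediate
24 | tricyclic 9-hydroxy-2,4-dione: ring A (C1H2, C2=O, C3H2, C4=O, C5, C9) cis-fused at C5–C9 to the cyclopentane, C9–OH trans to C4 | C=C(C)[C@@H]1CC[C@H]2[C@H](CC=C(C)C)C(C)(C)[C@]3(O)CC(=O)CC(=O)[C@]23CC1(C)C | intermediate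
25 | 4-methoxy enone of 24 (C3=C4–OMe, C2 ketone, C9–OH) | C=C(C)[C@@H]1CC[C@H]2[C@H](CC=C(C)C)C(C)(C)[C@]3(O)CC(=O)C=C(OC)[C@]23CC1(C)C | intermediate
26 | C1-[methoxy(phenyl)-λ3-iodanyl] derivative of 25 | C=C(C)[C@@H]1CC[C@H]2[C@H](CC=C(C)C)C(C)(C)[C@]3(O)C(I(OC)c4ccccc4)C(=O)C=C(OC)[C@]23CC1(C)C | intermediate
27 | bicyclo[3.3.1]nonane vinylogous ester: C1–H, C2 ketone, C3–H, C4–OMe, C9 ketone, cycloheptane fused at C5–C6, prenyl at C7 | C=C(C)[C@@H]1CC[C@H]2[C@H](CC=C(C)C)C(C)(C)[C@@H]3C(=O)C=C(OC)[C@@]2(CC1(C)C)C3=O | intermediate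
28 | 3,4-dihydroxybenzoic acid | O=C(O)c1ccc(O)c(O)c1 | starting material
29 | tert-butyldimethylsilyl 3,4-bis(tert-butyldimethylsilyloxy)benzoate | O=C(O[Si](C)(C)C(C)(C)C)c1ccc(O[Si](C)(C)C(C)(C)C)c(O[Si](C)(C)C(C)(C)C)c1 | intermediate
30 | 3,4-bis(tert-butyldimethylsilyloxy)benzoyl chloride | O=C(Cl)c1ccc(O[Si](C)(C)C(C)(C)C)c(O[Si](C)(C)C(C)(C)C)c1 | intermediate
31 | C3-lithio derivative of 27 | C=C(C)[C@@H]1CC[C@H]2[C@H](CC=C(C)C)C(C)(C)[C@@H]3C(=O)C([Li])=C(OC)[C@@]2(CC1(C)C)C3=O | intermediate
32 | 3-[3,4-bis(tert-butyldimethylsilyloxy)benzoyl] derivative of 27 | C=C(C)[C@@H]1CC[C@H]2[C@H](CC=C(C)C)C(C)(C)[C@@H]3C(=O)C(C(=O)c4ccc(O[Si](C)(C)C(C)(C)C)c(O[Si](C)(C)C(C)(C)C)c4)=C(OC)[C@@]2(CC1(C)C)C3=O | intermediate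
33 | C1-lithio (bridgehead) derivative of 32 | C=C(C)[C@@H]1CC[C@H]2[C@H](CC=C(C)C)C(C)(C)[C@]3([Li])C(=O)C(C(=O)c4ccc(O[Si](C)(C)C(C)(C)C)c(O[Si](C)(C)C(C)(C)C)c4)=C(OC)[C@@]2(CC1(C)C)C3=O | intermediate
34 | 1-prenyl-3-aroyl-4-methoxy precursor (O-methyl, bis-silyl protected target) | C=C(C)[C@@H]1CC[C@H]2[C@H](CC=C(C)C)C(C)(C)[C@]3(CC=C(C)C)C(=O)C(C(=O)c4ccc(O[Si](C)(C)C(C)(C)C)c(O[Si](C)(C)C(C)(C)C)c4)=C(OC)[C@@]2(CC1(C)C)C3=O | intermediate
35 | CNP0140614.2, (1S,5S,6S,7S,12S) in the route locants: 3-(3,4-dihydroxybenzoyl)-4-hydroxy-8,8,11,11-tetramethyl-1,7-diprenyl-12-isopropenyl bicyclo[3.3.1]non-3-ene-2,9-dione with the cycloheptane fused at C5–C6 | C=C(C)[C@@H]1CC[C@H]2[C@H](CC=C(C)C)C(C)(C)[C@]3(CC=C(C)C)C(=O)C(C(=O)c4ccc(O)c(O)c4)=C(O)[C@@]2(CC1(C)C)C3=O | target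

**Step count and risks**
Total step count: 21. Longest linear sequence: 16 steps (steps 1–6, 10–16, 19–21).

Steps most likely to fail:

Step 14. Proton transfer from C3–H2 to the terminal enolate of 23 may outrun the aldol closure onto the C9 ketone, which is flanked by two quaternary carbons, so that only open-chain material results; acylation on the enolate face syn to C14 is a second concern. Fallback, setting out from 20 and returning at 24: the enolate of 20 is acylated with diketene and quenched cold with acetic acid to give the open-chain C5-acetoacetyl ketone F1. Its 1,3-diketone is converted with Me3SiOTf/Et3N into the 1,3-bis(trimethylsilyloxy)diene F2 (the C9 ketone cannot enolise). TiCl4 in CH2Cl2 at −78 °C then closes ring A by an intramolecular vinylogous Mukaiyama aldol addition of the terminal diene carbon C1 to C9, giving 24 after aqueous work-up.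

Step 16. Iodane 26 may collapse by attack of the C9 oxygen on C1 (epoxide formation) or by migration of the C5–C9 bond instead of the C8–C9 bond, and the basic medium may cleave the C1–C9 bond by retro-aldol reaction. Fallback, setting out from 25 and returning at 27: deprotonation with LiN(i-Pr)2 (2.2 equiv, alkoxide and C1 enolate) and quenching with I2 gives the α′-iodo ketone F3. AgBF4 with 2,6-di-tert-butylpyridine in CH2Cl2 then ionises the C1–I bond under non-basic conditions with migration of C8 (halohydrin-type semipinacol rearrangement), giving 27.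

Step 20. Deprotonation of the congested bridgehead C1–H next to the quaternary C8 may be incomplete, and alkylation of the hindered bridgehead anion may be slow. Fallback, setting out from 25 and returning at 34: the prenyl group is introduced before ring expansion by kinetic α′-alkylation of the vinylogous ester (LiN(i-Pr)2, 2.2 equiv, then prenyl bromide), giving the C1-prenylated hydroxy enone F4. Ring expansion under the conditions of step 16 then creates the quaternary C1 directly and gives the 1-prenyl bicyclic vinylogous ester F5. C3 aroylation of F5 with 30 under the conditions of step 19 gives 34.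

**Further compounds**
F1 | step 14 | open-chain C5-acetoacetyl hydroazulenone (protonated form of 23) | C=C(C)[C@@H]1CC[C@H]2[C@H](CC=C(C)C)C(C)(C)C(=O)[C@]2(CC1(C)C)C(=O)CC(C)=O
F2 | step 14 | 1,3-bis(trimethylsilyloxy)diene of F1 | C=C(C)[C@@H]1CC[C@H]2[C@H](CC=C(C)C)C(C)(C)C(=O)[C@]2(CC1(C)C)C(O[Si](C)(C)C)=CC(=C)O[Si](C)(C)C
F3 | step 16 | C1-iodo derivative of 25 | C=C(C)[C@@H]1CC[C@H]2[C@H](CC=C(C)C)C(C)(C)[C@]3(O)C(I)C(=O)C=C(OC)[C@]23CC1(C)C
F4 | step 20 | C1-prenyl derivative of 25 | C=C(C)[C@@H]1CC[C@H]2[C@H](CC=C(C)C)C(C)(C)[C@]3(O)C(CC=C(C)C)C(=O)C=C(OC)[C@]23CC1(C)C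
F5 | step 20 | 1-prenyl analogue of 27 | C=C(C)[C@@H]1CC[C@H]2[C@H](CC=C(C)C)C(C)(C)[C@]3(CC=C(C)C)C(=O)C=C(OC)[C@@]2(CC1(C)C)C3=O
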